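Everything rests on disconnecting the chroman O1–C8a bond. The precursor is a 4-methoxy-2,3-dimethylphenol bearing, ortho to methoxy, the hydroxyalkyl chain of hydroborated (S)-linalool. Because arene carbon C8a lies para to the C6 oxygen, two-electron oxidation of this phenol makes C8a electrophilic and the tertiary hydroxyl on C2 adds there. One operation thus closes the pyran ring (O1, C2, C3, C4, C4a, C8a) as an 8a-methoxy quinone monoketal, breaking only the O–H bond at stereocentre C2; mild reduction then restores the arene. The side chain (C1'–C33' from C2) is completed by sulfone coupling at C5'–C6' with a fragment carrying the (S)-C24' carbinol.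

Key step: step 5

Remark: CIP analysis of the target gives 2S at the chroman carbon and 24'S in the chain; with the side chain numbered C1'–C33' outward from C2 the sulfone fragment spans C6'–C33' (28 chain carbons); (S)-linalool of high enantiomeric purity is assumed to be available.

Step 1
Reactants: 1 2,3-dimethylanisole
Product: 2 1-(4-methoxy-2,3-dimethylphenyl)ethan-1-one
Conditions: AcCl, AlCl3, CH2Cl2, 0 °C
Reagents that add atoms: acetyl chloride CC(=O)Cl
Why: Friedel–Crafts acylation should go para to the methoxy group, the strongest director on the ring, and so marks the carbon that becomes C6 of the chroman.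

Step 2
Reactants: 2 1-(4-methoxy-2,3-dimethylphenyl)ethan-1-one
Product: 3 4-methoxy-2,3-dimethylphenyl acetate
Conditions: mCPBA, CH2Cl2, rt
Reagents that add atoms: 3-chloroperbenzoic acid OOC(=O)c1cccc(Cl)c1
Why: In this Baeyer–Villiger oxidation the electron-rich aryl group migrates in preference to methyl, so the C6 oxygen arrives already masked as an acetate and differentiated from the methoxy oxygen.

Step 3
Reactants: 3 4-methoxy-2,3-dimethylphenyl acetate
Product: 4 5-bromo-4-methoxy-2,3-dimethylphenyl acetate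
Conditions: NBS, MeCN, rt, dark
Reagents that add atoms: N-bromosuccinimide O=C1CCC(=O)N1Br
Why: Electrophilic aromatic bromination should occur ortho to methoxy (and para to a methyl group) because acetoxy is a far weaker activator, which places the halogen on the future C4a.

Step 4
Reactants: 5 (S)-linalool; 4 5-bromo-4-methoxy-2,3-dimethylphenyl acetate
Product: 8 5-[(3S)-3-hydroxy-3,7-dimethyloct-6-en-1-yl]-4-methoxy-2,3-dimethylphenol, via alkylborane 6 (not isolated), via aryl acetate 7 (not isolated)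
Conditions: 9-BBN (1.5 equiv), THF, 0 °C to rt; then 4, Pd(OAc)2 (cat.), SPhos, aq. K3PO4, THF, 60 °C; then NaOH, MeOH, rt
Reagents that add atoms: none
Why: 9-BBN hydroborates only the monosubstituted vinyl group and places boron on the terminal carbon, the B-alkyl Suzuki–Miyaura coupling then forms C4–C4a and saponification frees the phenol, while the carbinol carbon is a spectator and keeps its configuration.

Step 5
Reactants: 8 5-[(3S)-3-hydroxy-3,7-dimethyloct-6-en-1-yl]-4-methoxy-2,3-dimethylphenol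
Product: 9 (2S)-8a-methoxy-2,7,8-trimethyl-2-(4-methylpent-3-en-1-yl)-2,3,4,8a-tetrahydro-6H-chromen-6-one (mixture of C8a epimers)
Conditions: PhI(OAc)2 (1.1 equiv), NaHCO3, MeCN/CH2Cl2, 0 °C
Reagents that add atoms: none
Why: The phenol exchanges for acetate on trivalent iodine and loss of iodobenzene leaves a phenoxenium ion whose charge the methoxy oxygen holds at C8a as an oxocarbenium ion, to which the C2 hydroxyl adds to give the mixed ketal. The closest known reaction type is the PhI(OAc)2 oxidation of 4-alkoxyphenols to quinone monoketals with capture by an internal alcohol (oxidative dearomatisation). The pyran ring (O1, C2, C3, C4, C4a, C8a) closes in a 6-exo-trig mode. The new C8a stereocentre forms without control, which is of no consequence because both epimers lose it again in step 6, and C2 keeps its S configuration because only its O–H bond reacts. The step needs attack at C8a and not at C5, which the hydroxyl could reach through a ring of the same size, and ring closure must outrun capture by external nucleophiles; the para-methoxy group, which localises the charge at C8a, the non-nucleophilic solvent and the NaHCO3 buffer should secure this.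

Step 6
Reactants: 9 (2S)-8a-methoxy-2,7,8-trimethyl-2-(4-methylpent-3-en-1-yl)-2,3,4,8a-tetrahydro-6H-chromen-6-one
Product: 10 (2S)-2,7,8-trimethyl-2-(4-methylpent-3-en-1-yl)-3,4-dihydro-2H-chromen-6-ol
Conditions: L-ascorbic acid, AcOH, THF/H2O, rt, argon
Reagents that add atoms: none
Why: Acid-assisted loss of methanol from the mixed ketal gives a chromanoxylium ion that ascorbic acid reduces by two electrons to the aromatic chroman-6-ol, the known reduction of 8a-alkoxytocopherones, and the C2–O1 bond is never broken so C2 stays S.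

Step 7
Reactants: 10 (2S)-2,7,8-trimethyl-2-(4-methylpent-3-en-1-yl)-3,4-dihydro-2H-chromen-6-ol
Product: 11 tert-butyldimethyl{[(2S)-2,7,8-trimethyl-2-(4-methylpent-3-en-1-yl)-3,4-dihydro-2H-chromen-6-yl]oxy}silane
Conditions: TBSCl, imidazole, DMF, rt
Reagents that add atoms: tert-butyldimethylsilyl chloride CC(C)(C)[Si](C)(C)Cl
Why: Silylation masks the oxidation-prone chromanol for the peroxide, bromination and carbanion steps and can later be undone by fluoride without acid.

Step 8
Reactants: 11 tert-butyldimethyl{[(2S)-2,7,8-trimethyl-2-(4-methylpent-3-en-1-yl)-3,4-dihydro-2H-chromen-6-yl]oxy}silane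
Product: 12 (2E)-5-[(2S)-6-{[tert-butyl(dimethyl)silyl]oxy}-2,7,8-trimethyl-3,4-dihydro-2H-chromen-2-yl]-2-methylpent-2-en-1-ol
Conditions: SeO2 (cat.), t-BuOOH, salicylic acid (cat.), CH2Cl2, rt
Reagents that add atoms: selenium dioxide O=[Se]=O; tert-butyl hydroperoxide CC(C)(C)OO
Why: Catalytic SeO2 allylic oxidation (ene reaction followed by a 2,3-sigmatropic shift) hydroxylates the E-methyl group of the isopropylidene terminus, giving the E-allylic alcohol at C5' and thereby the E geometry of C3'=C4'.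

Step 9
Reactants: 12 (2E)-5-[(2S)-6-{[tert-butyl(dimethyl)silyl]oxy}-2,7,8-trimethyl-3,4-dihydro-2H-chromen-2-yl]-2-methylpent-2-en-1-ol
Product: 13 {[(2S)-2-[(3E)-5-bromo-4-methylpent-3-en-1-yl]-2,7,8-trimethyl-3,4-dihydro-2H-chromen-6-yl]oxy}(tert-butyl)dimethylsilane
Conditions: CBr4, PPh3, CH2Cl2, 0 °C
Reagents that add atoms: carbon tetrabromide BrC(Br)(Br)Br
Why: The Appel reaction converts the primary allylic alcohol into the bromide by direct displacement under neutral conditions, without allylic shift, loss of alkene geometry or cleavage of the aryl silyl ether.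

Step 10
Reactants: 14 (2E,6E)-farnesol
Product: 15 [(2S,3S)-3-[(3E)-4,8-dimethylnona-3,7-dien-1-yl]-3-methyloxiran-2-yl]methanol
Conditions: Ti(OiPr)4 (cat.), L-(+)-diethyl tartrate (cat.), t-BuOOH, 4 Å MS, CH2Cl2, −20 °C
Reagents that add atoms: tert-butyl hydroperoxide CC(C)(C)OO
Why: Sharpless asymmetric epoxidation acts only on the allylic alcohol alkene, and the L-(+)-tartrate ligand directs oxygen to the face that gives the (2S,3S)-epoxide, which sets the future C24' stereocentre.

Step 11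
Reactants: 15 [(2S,3S)-3-[(3E)-4,8-dimethylnona-3,7-dien-1-yl]-3-methyloxiran-2-yl]methanol
Product: 16 (2S,3R)-3-(chloromethyl)-2-[(3E)-4,8-dimethylnona-3,7-dien-1-yl]-2-methyloxirane
Conditions: PPh3, CCl4, NaHCO3, reflux
Reagents that add atoms: carbon tetrachloride ClC(Cl)(Cl)Cl
Why: Appel chlorination replaces the primary hydroxyl by chloride under neutral conditions and leaves the epoxide and both its stereocentres as they are (the descriptor of the CH carbon changes only because chlorine raises the rank of the CH2Cl arm).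

Step 12
Reactants: 16 (2S,3R)-3-(chloromethyl)-2-[(3E)-4,8-dimethylnona-3,7-dien-1-yl]-2-methyloxirane
Product: 17 (3S,6E)-3,7,11-trimethyldodeca-6,10-dien-1-yn-3-ol
Conditions: LiN(iPr)2 (3.5 equiv), THF, −35 to 0 °C
Reagents that add atoms: none
Why: Base-induced double elimination of the 2,3-epoxy chloride (deprotonation next to chlorine with opening of the epoxide to a chlorovinyl alkoxide, then dehydrochlorination) gives the terminal alkyne, and because the C–O bond at the quaternary carbon is kept the tertiary propargylic alcohol should form as the S enantiomer.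

Step 13
Reactants: 18 (2E,6E,10E)-geranylgeraniol
Product: 20 {[(2E,6E,10E)-3,7,11,15-tetramethylhexadeca-2,6,10,14-tetraen-1-yl]sulfonyl}benzene, via geranylgeranyl bromide 19 (not isolated)
Conditions: PBr3, Et2O, 0 °C; then PhSO2Na, DMF, rt
Reagents that add atoms: sodium benzenesulfinate [Na+].[O-]S(=O)c1ccccc1
Why: PBr3 gives the primary allylic bromide and sulfinate then displaces bromide through sulfur at the primary carbon, the standard preparation of prenyl-type sulfones with retention of the 2E geometry.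

Step 14
Reactants: 20 {[(2E,6E,10E)-3,7,11,15-tetramethylhexadeca-2,6,10,14-tetraen-1-yl]sulfonyl}benzene
Product: 21 (2E,6E,10E,14E)-2,6,10,14-tetramethyl-16-(phenylsulfonyl)hexadeca-2,6,10,14-tetraen-1-ol
Conditions: SeO2 (cat.), t-BuOOH, salicylic acid (cat.), CH2Cl2, 0 °C to rt
Reagents that add atoms: selenium dioxide O=[Se]=O; tert-butyl hydroperoxide CC(C)(C)OO
Why: Catalytic SeO2 allylic oxidation favours the E-methyl group of the terminal isopropylidene unit, the most accessible alkene and the one farthest from the electron-withdrawing sulfone, giving the E-allylic alcohol whose carbinol carbon becomes C21'.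

Step 15
Reactants: 21 (2E,6E,10E,14E)-2,6,10,14-tetramethyl-16-(phenylsulfonyl)hexadeca-2,6,10,14-tetraen-1-ol
Product: 22 {[(2E,6E,10E,14E)-16-bromo-3,7,11,15-tetramethylhexadeca-2,6,10,14-tetraen-1-yl]sulfonyl}benzene
Conditions: CBr4, PPh3, CH2Cl2, 0 °C
Reagents that add atoms: carbon tetrabromide BrC(Br)(Br)Br
Why: The Appel reaction gives the primary allylic bromide by direct displacement under neutral conditions, to which the sulfone and the alkene geometries are inert.

Step 16
Reactants: 17 (3S,6E)-3,7,11-trimethyldodeca-6,10-dien-1-yn-3-ol; 22 {[(2E,6E,10E,14E)-16-bromo-3,7,11,15-tetramethylhexadeca-2,6,10,14-tetraen-1-yl]sulfonyl}benzene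
Product: 23 (2E,6E,10E,14E,19S,22E)-3,7,11,15,19,23,27-heptamethyl-1-(phenylsulfonyl)octacosa-2,6,10,14,22,26-hexaen-17-yn-19-ol
Conditions: CuI (cat.), K2CO3, DMF, rt
Reagents that add atoms: none
Why: The copper acetylide formed under carbonate conditions substitutes the primary allylic bromide at its unhindered CH2 terminus (copper-mediated alkyne allylation to a skipped enyne), forming C21'–C22' without protection of the tertiary alcohol and with a base too weak to deprotonate the sulfone.

Step 17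
Reactants: 23 (2E,6E,10E,14E,19S,22E)-3,7,11,15,19,23,27-heptamethyl-1-(phenylsulfonyl)octacosa-2,6,10,14,22,26-hexaen-17-yn-19-ol
Product: 24 (2E,6E,10E,14E,17E,19S,22E)-3,7,11,15,19,23,27-heptamethyl-1-(phenylsulfonyl)octacosa-2,6,10,14,17,22,26-heptaen-19-ol
Conditions: NaAlH2(OCH2CH2OMe)2, THF, 0 °C to rt; aq. potassium sodium tartrate
Reagents that add atoms: none
Why: The alkoxyaluminate formed from the propargylic alcohol delivers hydride intramolecularly in a trans-hydroalumination, so protonation should give only the E-alkene C22'=C23', while isolated alkenes and the aryl sulfone are not reduced under these conditions.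

Step 18
Reactants: 24 (2E,6E,10E,14E,17E,19S,22E)-3,7,11,15,19,23,27-heptamethyl-1-(phenylsulfonyl)octacosa-2,6,10,14,17,22,26-heptaen-19-ol; 13 {[(2S)-2-[(3E)-5-bromo-4-methylpent-3-en-1-yl]-2,7,8-trimethyl-3,4-dihydro-2H-chromen-6-yl]oxy}(tert-butyl)dimethylsilane
Product: 25 tert-butyl{[(2S)-2-[(3E,7E,11E,15E,19E,22E,24S,27E)-24-hydroxy-4,8,12,16,20,24,28,32-octamethyl-6-(phenylsulfonyl)tritriaconta-3,7,11,15,19,22,27,31-octaen-1-yl]-2,7,8-trimethyl-3,4-dihydro-2H-chromen-6-yl]oxy}dimethylsilane (both C6' epimers)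
Conditions: n-BuLi (2.1 equiv), THF/DMPU, −78 °C; then 13, −78 to −40 °C
Reagents that add atoms: none
Why: The dianion (lithium alkoxide and allylic sulfonyl carbanion) is alkylated at the carbon next to sulfur by the allylic bromide (Biellmann-type prenyl sulfone coupling), forming C5'–C6'; the new sulfone-bearing stereocentre is uncontrolled and disappears in the next step.

Step 19
Reactants: 25 tert-butyl{[(2S)-2-[(3E,7E,11E,15E,19E,22E,24S,27E)-24-hydroxy-4,8,12,16,20,24,28,32-octamethyl-6-(phenylsulfonyl)tritriaconta-3,7,11,15,19,22,27,31-octaen-1-yl]-2,7,8-trimethyl-3,4-dihydro-2H-chromen-6-yl]oxy}dimethylsilane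
Product: 26 tert-butyl{[(2S)-2-[(3E,7E,11E,15E,19E,22E,24S,27E)-24-hydroxy-4,8,12,16,20,24,28,32-octamethyltritriaconta-3,7,11,15,19,22,27,31-octaen-1-yl]-2,7,8-trimethyl-3,4-dihydro-2H-chromen-6-yl]oxy}dimethylsilane
Conditions: PdCl2(dppp) (cat.), LiBHEt3, THF, 0 °C
Reagents that add atoms: none
Why: Zerovalent palladium formed in the flask ionises the allylic C–S bond and hydride is delivered to the less substituted terminus of the allyl complex, so this reductive desulfonylation should leave C7'=C8' in place and E and spare the tertiary alkoxide, the skipped diene and the silyl ether.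

Step 20
Reactants: 26 tert-butyl{[(2S)-2-[(3E,7E,11E,15E,19E,22E,24S,27E)-24-hydroxy-4,8,12,16,20,24,28,32-octamethyltritriaconta-3,7,11,15,19,22,27,31-octaen-1-yl]-2,7,8-trimethyl-3,4-dihydro-2H-chromen-6-yl]oxy}dimethylsilane
Product: 27 (2S)-2-[(3E,7E,11E,15E,19E,22E,24S,27E)-24-hydroxy-4,8,12,16,20,24,28,32-octamethyltritriaconta-3,7,11,15,19,22,27,31-octaen-1-yl]-2,7,8-trimethyl-3,4-dihydro-2H-chromen-6-ol (CNP0323443.2)
Conditions: Bu4NF, AcOH, THF, 0 °C, argon
Reagents that add atoms: none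
Why: Fluoride cleaves the aryl silyl ether under buffered, non-acidic conditions that spare the acid-sensitive tertiary allylic alcohol and the polyene, releasing the target.

Compound list

1 | 2,3-dimethylanisole (1-methoxy-2,3-dimethylbenzene) | COc1cccc(C)c1C | starting material
2 | 1-(4-methoxy-2,3-dimethylphenyl)ethan-1-one | CC(=O)c1ccc(OC)c(C)c1C | intermediate
3 | 4-methoxy-2,3-dimethylphenyl acetate | CC(=O)Oc1ccc(OC)c(C)c1C | intermediate
4 | 5-bromo-4-methoxy-2,3-dimethylphenyl acetate | CC(=O)Oc1cc(Br)c(OC)c(C)c1C | intermediate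
5 | (S)-linalool, (3S)-3,7-dimethylocta-1,6-dien-3-ol | CC(C)=CCC[C@@](O)(C)C=C | starting material
6 | 9-[(3R)-3-hydroxy-3,7-dimethyloct-6-en-1-yl]-9-borabicyclo[3.3.1]nonane (same spatial arrangement as in 5; the descriptor changes because the borylethyl arm ranks below the homoprenyl arm; formed in the flask) | CC(C)=CCC[C@@](O)(C)CCB1C2CCCC1CCC2 | intermediate
7 | 5-[(3S)-3-hydroxy-3,7-dimethyloct-6-en-1-yl]-4-methoxy-2,3-dimethylphenyl acetate (formed in the flask) | CC(C)=CCC[C@@](O)(C)CCc1cc(OC(C)=O)c(C)c(C)c1OC | intermediate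
8 | 5-[(3S)-3-hydroxy-3,7-dimethyloct-6-en-1-yl]-4-methoxy-2,3-dimethylphenol | CC(C)=CCC[C@@](O)(C)CCc1cc(O)c(C)c(C)c1OC | intermediate
9 | (2S)-8a-methoxy-2,7,8-trimethyl-2-(4-methylpent-3-en-1-yl)-2,3,4,8a-tetrahydro-6H-chromen-6-one (C8a epimers) | CC(C)=CCC[C@@]1(C)CCC2=CC(=O)C(C)=C(C)C2(OC)O1 | intermediate
10 | (2S)-2,7,8-trimethyl-2-(4-methylpent-3-en-1-yl)-3,4-dihydro-2H-chromen-6-ol | CC(C)=CCC[C@@]1(C)CCc2cc(O)c(C)c(C)c2O1 | intermediate
11 | tert-butyldimethyl{[(2S)-2,7,8-trimethyl-2-(4-methylpent-3-en-1-yl)-3,4-dihydro-2H-chromen-6-yl]oxy}silane | CC(C)=CCC[C@@]1(C)CCc2cc(O[Si](C)(C)C(C)(C)C)c(C)c(C)c2O1 | intermediate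
12 | (2E)-5-[(2S)-6-{[tert-butyl(dimethyl)silyl]oxy}-2,7,8-trimethyl-3,4-dihydro-2H-chromen-2-yl]-2-methylpent-2-en-1-ol | OC/C(C)=C/CC[C@@]1(C)CCc2cc(O[Si](C)(C)C(C)(C)C)c(C)c(C)c2O1 | intermediate
13 | {[(2S)-2-[(3E)-5-bromo-4-methylpent-3-en-1-yl]-2,7,8-trimethyl-3,4-dihydro-2H-chromen-6-yl]oxy}(tert-butyl)dimethylsilane | BrC/C(C)=C/CC[C@@]1(C)CCc2cc(O[Si](C)(C)C(C)(C)C)c(C)c(C)c2O1 | intermediate
14 | (2E,6E)-farnesol | CC(C)=CCC/C(C)=C/CC/C(C)=C/CO | starting material
15 | [(2S,3S)-3-[(3E)-4,8-dimethylnona-3,7-dien-1-yl]-3-methyloxiran-2-yl]methanol | CC(C)=CCC/C(C)=C/CC[C@]1(C)O[C@H]1CO | intermediate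
16 | (2S,3R)-3-(chloromethyl)-2-[(3E)-4,8-dimethylnona-3,7-dien-1-yl]-2-methyloxirane | CC(C)=CCC/C(C)=C/CC[C@]1(C)O[C@H]1CCl | intermediate
17 | (3S,6E)-3,7,11-trimethyldodeca-6,10-dien-1-yn-3-ol | CC(C)=CCC/C(C)=C/CC[C@](C)(O)C#C | intermediate
18 | (2E,6E,10E)-geranylgeraniol | CC(C)=CCC/C(C)=C/CC/C(C)=C/CC/C(C)=C/CO | starting material
19 | (2E,6E,10E)-geranylgeranyl bromide (formed in the flask) | CC(C)=CCC/C(C)=C/CC/C(C)=C/CC/C(C)=C/CBr | intermediate
20 | {[(2E,6E,10E)-3,7,11,15-tetramethylhexadeca-2,6,10,14-tetraen-1-yl]sulfonyl}benzene | CC(C)=CCC/C(C)=C/CC/C(C)=C/CC/C(C)=C/CS(=O)(=O)c1ccccc1 | intermediate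
21 | (2E,6E,10E,14E)-2,6,10,14-tetramethyl-16-(phenylsulfonyl)hexadeca-2,6,10,14-tetraen-1-ol | OC/C(C)=C/CC/C(C)=C/CC/C(C)=C/CC/C(C)=C/CS(=O)(=O)c1ccccc1 | intermediate
22 | {[(2E,6E,10E,14E)-16-bromo-3,7,11,15-tetramethylhexadeca-2,6,10,14-tetraen-1-yl]sulfonyl}benzene | BrC/C(C)=C/CC/C(C)=C/CC/C(C)=C/CC/C(C)=C/CS(=O)(=O)c1ccccc1 | intermediate
23 | (2E,6E,10E,14E,19S,22E)-3,7,11,15,19,23,27-heptamethyl-1-(phenylsulfonyl)octacosa-2,6,10,14,22,26-hexaen-17-yn-19-ol | CC(C)=CCC/C(C)=C/CC[C@](C)(O)C#CC/C(C)=C/CC/C(C)=C/CC/C(C)=C/CC/C(C)=C/CS(=O)(=O)c1ccccc1 | intermediate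
24 | (2E,6E,10E,14E,17E,19S,22E)-3,7,11,15,19,23,27-heptamethyl-1-(phenylsulfonyl)octacosa-2,6,10,14,17,22,26-heptaen-19-ol | CC(C)=CCC/C(C)=C/CC[C@](C)(O)/C=C/C/C(C)=C/CC/C(C)=C/CC/C(C)=C/CC/C(C)=C/CS(=O)(=O)c1ccccc1 | intermediate
25 | tert-butyl{[(2S)-2-[(3E,7E,11E,15E,19E,22E,24S,27E)-24-hydroxy-4,8,12,16,20,24,28,32-octamethyl-6-(phenylsulfonyl)tritriaconta-3,7,11,15,19,22,27,31-octaen-1-yl]-2,7,8-trimethyl-3,4-dihydro-2H-chromen-6-yl]oxy}dimethylsilane (both C6' epimers) | CC(C)=CCC/C(C)=C/CC[C@](C)(O)/C=C/C/C(C)=C/CC/C(C)=C/CC/C(C)=C/CC/C(C)=C/C(C/C(C)=C/CC[C@@]1(C)CCc2cc(O[Si](C)(C)C(C)(C)C)c(C)c(C)c2O1)S(=O)(=O)c1ccccc1 | intermediate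
26 | tert-butyl{[(2S)-2-[(3E,7E,11E,15E,19E,22E,24S,27E)-24-hydroxy-4,8,12,16,20,24,28,32-octamethyltritriaconta-3,7,11,15,19,22,27,31-octaen-1-yl]-2,7,8-trimethyl-3,4-dihydro-2H-chromen-6-yl]oxy}dimethylsilane | CC(C)=CCC/C(C)=C/CC[C@](C)(O)/C=C/C/C(C)=C/CC/C(C)=C/CC/C(C)=C/CC/C(C)=C/CC/C(C)=C/CC[C@@]1(C)CCc2cc(O[Si](C)(C)C(C)(C)C)c(C)c(C)c2O1 | intermediate
27 | (2S)-2-[(3E,7E,11E,15E,19E,22E,24S,27E)-24-hydroxy-4,8,12,16,20,24,28,32-octamethyltritriaconta-3,7,11,15,19,22,27,31-octaen-1-yl]-2,7,8-trimethyl-3,4-dihydro-2H-chromen-6-ol (CNP0323443.2) | CC(C)=CCC/C(C)=C/CC[C@](C)(O)/C=C/C/C(C)=C/CC/C(C)=C/CC/C(C)=C/CC/C(C)=C/CC/C(C)=C/CC[C@@]1(C)CCc2cc(O)c(C)c(C)c2O1 | target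

Total step count: 20 steps.
Longest linear sequence: 12 steps (steps 1 to 9, then 18 to 20).

Steps most likely to fail

Step 5. The oxidised arene may be intercepted by water or acetate, or go on to the ring-opened quinone, faster than the hydroxyl closes the ring. The fallback separates oxidation from ring closure and sets out from 8. PhI(OAc)2 in MeOH at 0 °C should give, by the standard solvent capture of 4-methoxyphenols, the dimethyl ketal 5-[(3S)-3-hydroxy-3,7-dimethyloct-6-en-1-yl]-4,4-dimethoxy-2,3-dimethylcyclohexa-2,5-dien-1-one F1. Brief exposure of this ketal to pyridinium p-toluenesulfonate in dry CH2Cl2 over 4 Å molecular sieves should then exchange one methoxy group for the tethered tertiary hydroxyl (intramolecular transketalisation with loss of methanol). The fallback comes back to the route at 9.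

Step 14. Allylic oxidation may spread over the internal trisubstituted alkenes and run on to the enal, eroding site selectivity. The fallback functionalises the terminus through a bromohydrin and sets out from 20. NBS in aqueous THF at 0 °C should add HOBr selectively to the terminal alkene to give (2E,6E,10E)-14-bromo-3,7,11,15-tetramethyl-1-(phenylsulfonyl)hexadeca-2,6,10-trien-15-ol F2. K2CO3 in MeOH closes this to the terminal epoxide 2,2-dimethyl-3-[(3E,7E,11E)-3,7,11-trimethyl-13-(phenylsulfonyl)trideca-3,7,11-trien-1-yl]oxirane F3. Al(OiPr)3 in hot toluene isomerises the epoxide to the allylic alcohol with a terminal methylene group, (6E,10E,14E)-2,6,10,14-tetramethyl-16-(phenylsulfonyl)hexadeca-1,6,10,14-tetraen-3-ol F4. PBr3 in Et2O at −10 °C should convert this alcohol with allylic transposition into the E primary bromide. The fallback comes back to the route at 22 and bypasses 21.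

Step 17. Hydride may deprotonate or attack the allylic sulfone, or the aluminate may isomerise the skipped enyne, before the alkyne is reduced. The fallback postpones the reduction until sulfur is gone and sets out from 23 and 13. Dianion alkylation of 23 with 13 (n-BuLi, THF/DMPU, −78 °C) should give tert-butyl{[(2S)-2-[(3E,7E,11E,15E,19E,24S,27E)-24-hydroxy-4,8,12,16,20,24,28,32-octamethyl-6-(phenylsulfonyl)tritriaconta-3,7,11,15,19,27,31-heptaen-22-yn-1-yl]-2,7,8-trimethyl-3,4-dihydro-2H-chromen-6-yl]oxy}dimethylsilane F5. PdCl2(dppp) with LiBHEt3 then removes the sulfonyl group to give tert-butyl{[(2S)-2-[(3E,7E,11E,15E,19E,24S,27E)-24-hydroxy-4,8,12,16,20,24,28,32-octamethyltritriaconta-3,7,11,15,19,27,31-heptaen-22-yn-1-yl]-2,7,8-trimethyl-3,4-dihydro-2H-chromen-6-yl]oxy}dimethylsilane F6. NaAlH2(OCH2CH2OMe)2 in THF finally reduces the propargylic alcohol to the E-alkene with no sulfone present. The fallback comes back to the route at 26.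

Further compounds

F1 | step 5 | 5-[(3S)-3-hydroxy-3,7-dimethyloct-6-en-1-yl]-4,4-dimethoxy-2,3-dimethylcyclohexa-2,5-dien-1-one | CC(C)=CCC[C@@](O)(C)CCC1=CC(=O)C(C)=C(C)C1(OC)OC
F2 | step 14 | (2E,6E,10E)-14-bromo-3,7,11,15-tetramethyl-1-(phenylsulfonyl)hexadeca-2,6,10-trien-15-ol (racemic at C14) | CC(C)(O)C(Br)CC/C(C)=C/CC/C(C)=C/CC/C(C)=C/CS(=O)(=O)c1ccccc1
F3 | step 14 | 2,2-dimethyl-3-[(3E,7E,11E)-3,7,11-trimethyl-13-(phenylsulfonyl)trideca-3,7,11-trien-1-yl]oxirane (racemic) | CC1(C)OC1CC/C(C)=C/CC/C(C)=C/CC/C(C)=C/CS(=O)(=O)c1ccccc1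
F4 | step 14 | (6E,10E,14E)-2,6,10,14-tetramethyl-16-(phenylsulfonyl)hexadeca-1,6,10,14-tetraen-3-ol (racemic) | C=C(C)C(O)CC/C(C)=C/CC/C(C)=C/CC/C(C)=C/CS(=O)(=O)c1ccccc1
F5 | step 17 | tert-butyl{[(2S)-2-[(3E,7E,11E,15E,19E,24S,27E)-24-hydroxy-4,8,12,16,20,24,28,32-octamethyl-6-(phenylsulfonyl)tritriaconta-3,7,11,15,19,27,31-heptaen-22-yn-1-yl]-2,7,8-trimethyl-3,4-dihydro-2H-chromen-6-yl]oxy}dimethylsilane (both C6' epimers) | CC(C)=CCC/C(C)=C/CC[C@](C)(O)C#CC/C(C)=C/CC/C(C)=C/CC/C(C)=C/CC/C(C)=C/C(C/C(C)=C/CC[C@@]1(C)CCc2cc(O[Si](C)(C)C(C)(C)C)c(C)c(C)c2O1)S(=O)(=O)c1ccccc1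
F6 | step 17 | tert-butyl{[(2S)-2-[(3E,7E,11E,15E,19E,24S,27E)-24-hydroxy-4,8,12,16,20,24,28,32-octamethyltritriaconta-3,7,11,15,19,27,31-heptaen-22-yn-1-yl]-2,7,8-trimethyl-3,4-dihydro-2H-chromen-6-yl]oxy}dimethylsilane | CC(C)=CCC/C(C)=C/CC[C@](C)(O)C#CC/C(C)=C/CC/C(C)=C/CC/C(C)=C/CC/C(C)=C/CC/C(C)=C/CC[C@@]1(C)CCc2cc(O[Si](C)(C)C(C)(C)C)c(C)c(C)c2O1
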